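The butenolide (ring B; benzofuranone numbering O1, C2=O, C3, C3a, C4–C7, C7a) is disconnected at O1–C7a and C2–O, back to dioxygen and the diene C7a=C3a–C3=C2. Its O1–C7a–C3a=C3–C2(=O) array is a cis-2-ene-1,4-dioxygenated unit, the footprint of O2 across a diene. Sensitised singlet oxygen adds to a palmitoylated ring-vinyl dienol ether, closing a 1,2-dioxine and setting C7a and the acetal carbon C2 in one operation; amine-induced Kornblum–DeLaMare cleavage then gives the lactone directly. The precursor, (1R)-4-[(E)-2-ethoxyethenyl]-3,5,5-trimethylcyclohex-3-en-1-yl palmitate, comes from Suzuki coupling of an enol triflate that already carries the palmitate, so the acid-labile dienol ether is made immediately before use.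

Key step: step 7

Assumption: the two reductases of step 1 are taken as available recombinant preparations with the stated selectivities; the methyl-bearing stereocentre they set is only a relay and is erased in step 3.

Step 1
Reactants: 1 ketoisophorone (2,6,6-trimethylcyclohex-2-ene-1,4-dione)
Product: 3 (4R,6R)-4-hydroxy-2,2,6-trimethylcyclohexan-1-one (trans-actinol), via (6R)-levodione 2 (not isolated)
Conditions: OYE2 ene-reductase, NADP+ (cat.), glucose, glucose dehydrogenase, KH2PO4/K2HPO4 buffer pH 7, 30 °C; then levodione reductase, NAD+ (cat.), 30 °C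
Reagents that add atoms: none
Why: A known two-enzyme cascade: the ene-reductase performs an asymmetric conjugate reduction of the enedione C=C that fixes the methyl-bearing carbon as R, and the levodione reductase then reduces only the unhindered C4 carbonyl from the face that gives the 4R alcohol trans to that methyl, the hindered C1 ketone being left for step 3.

Step 2
Reactants: 3 (4R,6R)-4-hydroxy-2,2,6-trimethylcyclohexan-1-one
Product: 4 (4R,6R)-4-[(tert-butyldimethylsilyl)oxy]-2,2,6-trimethylcyclohexan-1-one
Conditions: TBSCl, imidazole, DMF, rt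
Reagents that add atoms: tert-butyldimethylsilyl chloride, CC(C)(C)[Si](C)(C)Cl
Why: Imidazole-promoted O-silylation of the secondary alcohol is routine and removes the only acidic O–H before the strong-base enolisation, without touching either stereocentre.

Step 3
Reactants: 4 (4R,6R)-4-[(tert-butyldimethylsilyl)oxy]-2,2,6-trimethylcyclohexan-1-one
Product: 6 (4R)-4-[(tert-butyldimethylsilyl)oxy]-2,6,6-trimethylcyclohex-1-en-1-yl trifluoromethanesulfonate, via lithium enolate 5 (not isolated)
Conditions: LiN(iPr)2, THF, −78 → 0 °C; then PhNTf2, −78 °C → rt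
Reagents that add atoms: N-phenylbis(trifluoromethanesulfonimide), O=S(=O)(N(c1ccccc1)S(=O)(=O)C(F)(F)F)C(F)(F)F
Why: The ketone can enolise only toward the methyl-bearing carbon, so deprotonation with LiN(iPr)2 and O-sulfonylation of the lithium enolate with PhNTf2 (enol triflate formation) should give one tetrasubstituted enol triflate, erasing the relay centre while the silyloxy carbon, γ to the carbonyl and not eliminable, keeps its R configuration.

Step 4
Reactants: 6 (4R)-4-[(tert-butyldimethylsilyl)oxy]-2,6,6-trimethylcyclohex-1-en-1-yl trifluoromethanesulfonate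
Product: 7 (4R)-4-hydroxy-2,6,6-trimethylcyclohex-1-en-1-yl trifluoromethanesulfonate
Conditions: 48% aq. HF, MeCN, 0 °C → rt
Reagents that add atoms: none
Why: Acidic fluoride cleaves the secondary silyl ether (protodesilylation) while the enol triflate, inert to acid, is spared the S–O cleavage that basic fluoride sources can cause.

Step 5
Reactants: 7 (4R)-4-hydroxy-2,6,6-trimethylcyclohex-1-en-1-yl trifluoromethanesulfonate; 8 palmitoyl chloride (hexadecanoyl chloride)
Product: 9 (1R)-3,5,5-trimethyl-4-[(trifluoromethanesulfonyl)oxy]cyclohex-3-en-1-yl hexadecanoate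
Conditions: pyridine, DMAP (cat.), CH2Cl2, 0 °C → rt
Reagents that add atoms: none
Why: DMAP-catalysed acylation (nucleophilic catalysis) of the unhindered equatorial secondary alcohol with the acid chloride proceeds with retention at the carbinol carbon and installs the final ester while the molecule is still robust.

Step 6
Reactants: 9 (1R)-3,5,5-trimethyl-4-[(trifluoromethanesulfonyl)oxy]cyclohex-3-en-1-yl hexadecanoate; 10 (E)-2-ethoxyvinylboronic acid pinacol ester
Product: 11 (1R)-4-[(E)-2-ethoxyethenyl]-3,5,5-trimethylcyclohex-3-en-1-yl hexadecanoate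
Conditions: Pd(OAc)2 (5 mol %), SPhos (2-dicyclohexylphosphino-2′,6′-dimethoxybiphenyl, 10 mol %), K3PO4, THF/H2O (10:1), degassed, 50 °C
Reagents that add atoms: none
Why: Suzuki–Miyaura coupling, with retention of the (E) geometry of the alkenylboronate, should join the arm to the hindered enol triflate because the bulky electron-rich biarylphosphine speeds oxidative addition to zerovalent palladium and reductive elimination, while the mild phosphate base and the absence of any acid spare the palmitate and the new enol ether (work-up and chromatography on Et3N-deactivated silica).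

Step 7
Reactants: 11 (1R)-4-[(E)-2-ethoxyethenyl]-3,5,5-trimethylcyclohex-3-en-1-yl hexadecanoate
Product: 12 (3R,7S,8aR)-3-ethoxy-5,5,8a-trimethyl-3,5,6,7,8,8a-hexahydro-1,2-benzodioxin-7-yl hexadecanoate (peroxide O1 on the methyl-bearing ring-fusion carbon, O2 on the ethoxy acetal carbon, C4=C4a double bond)
Conditions: O2, meso-tetraphenylporphyrin (0.5 mol %), white LED, toluene (filtered through basic alumina), −78 °C
Reagents that add atoms: dioxygen, O=O
Why: Singlet oxygen, formed by energy transfer from the photoexcited porphyrin, adds as the 2π partner across the termini of the electron-rich s-cis diene C7a=C3a–C3=C2 in a concerted suprafacial [4+2] cycloaddition, the known reaction type being endoperoxide formation from 1-alkoxy-1,3-dienes and from ionone-type ring-vinyl dienes. The single new ring, the six-membered 3,6-dihydro-1,2-dioxine, is closed by cycloaddition, with the C7a–O1 and C2–O bonds formed in the same event and the C3a=C3 double bond left cis inside it. C7a is set by the diene face attacked: the equatorial C6 palmitate locks the half-chair of ring A with the pseudoaxial C4 methyl on the face anti to the ester, the vinyl arm twists to place H3 between the two C4 methyls and so tilts C2 toward the ester face, and the converging lobes at C7a and C2 then lie on the anti face, which is also the axial chair-forming trajectory at C7a, so O1 should enter trans to the ester oxygen (7aR in target numbering). The acetal carbon follows from suprafaciality, because on the (E)-enol ether the ethoxy group is the outside substituent and its configuration is tied to that of C7a (3R,8aR in the dioxine numbering). The step needs [4+2] to outrun the ene reaction at the tetrasubstituted ring alkene and dioxetane formation at the enol ether; the C4 gem-dimethyl group excludes the s-trans rotamer, the ethoxy donor raises the diene HOMO, toluene at −78 °C disfavours the polar perepoxide and zwitterion pathways, and the non-hydrogen-bonding acyloxy group cannot steer oxygen to its own face as a free hydroxyl might.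

Step 8
Reactants: 12 (3R,7S,8aR)-3-ethoxy-5,5,8a-trimethyl-3,5,6,7,8,8a-hexahydro-1,2-benzodioxin-7-yl hexadecanoate (crude, used directly)
Product: 14 (−)-3-O-palmitoylloliolide, (6S,7aR)-4,4,7a-trimethyl-2-oxo-2,4,5,6,7,7a-hexahydro-1-benzofuran-6-yl hexadecanoate, via hydroxy ester 13 (not isolated)
Conditions: Et3N (2 equiv), CH2Cl2, −40 °C → rt; then DBU (0.1 equiv), rt
Reagents that add atoms: none
Why: Kornblum–DeLaMare rearrangement: the amine removes the only hydrogen on a peroxide-bearing carbon (the acetal H at C2, C7a having none), the O–O bond breaks to give the (Z)-hydroxy enoate, and the tertiary C7a oxygen held cis to the ethyl ester closes the butenolide by 5-exo-trig transesterification, with neither stereocentre touched.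

Compound list
1 | ketoisophorone (2,6,6-trimethylcyclohex-2-ene-1,4-dione) | CC1=CC(=O)CC(C)(C)C1=O | starting material
2 | (6R)-2,2,6-trimethylcyclohexane-1,4-dione ((6R)-levodione) | C[C@@H]1CC(=O)CC(C)(C)C1=O | intermediate
3 | (4R,6R)-4-hydroxy-2,2,6-trimethylcyclohexan-1-one (trans-actinol) | C[C@@H]1C[C@@H](O)CC(C)(C)C1=O | intermediate
4 | (4R,6R)-4-[(tert-butyldimethylsilyl)oxy]-2,2,6-trimethylcyclohexan-1-one | C[C@@H]1C[C@@H](O[Si](C)(C)C(C)(C)C)CC(C)(C)C1=O | intermediate
5 | lithium (4R)-4-[(tert-butyldimethylsilyl)oxy]-2,6,6-trimethylcyclohex-1-en-1-olate | CC(C)(C)[Si](C)(C)O[C@H]1CC(C)(C)C(O[Li])=C(C)C1 | intermediate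
6 | (4R)-4-[(tert-butyldimethylsilyl)oxy]-2,6,6-trimethylcyclohex-1-en-1-yl trifluoromethanesulfonate | CC(C)(C)[Si](C)(C)O[C@H]1CC(C)(C)C(OS(=O)(=O)C(F)(F)F)=C(C)C1 | intermediate
7 | (4R)-4-hydroxy-2,6,6-trimethylcyclohex-1-en-1-yl trifluoromethanesulfonate | O[C@H]1CC(C)(C)C(OS(=O)(=O)C(F)(F)F)=C(C)C1 | intermediate
8 | palmitoyl chloride (hexadecanoyl chloride) | CCCCCCCCCCCCCCCC(=O)Cl | starting material
9 | (1R)-3,5,5-trimethyl-4-[(trifluoromethanesulfonyl)oxy]cyclohex-3-en-1-yl hexadecanoate | CCCCCCCCCCCCCCCC(=O)O[C@H]1CC(C)(C)C(OS(=O)(=O)C(F)(F)F)=C(C)C1 | intermediate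
10 | (E)-2-ethoxyvinylboronic acid pinacol ester | CCO/C=C/B1OC(C)(C)C(C)(C)O1 | starting material
11 | (1R)-4-[(E)-2-ethoxyethenyl]-3,5,5-trimethylcyclohex-3-en-1-yl hexadecanoate | CCCCCCCCCCCCCCCC(=O)O[C@H]1CC(C)(C)C(/C=C/OCC)=C(C)C1 | intermediate
12 | (3R,7S,8aR)-3-ethoxy-5,5,8a-trimethyl-3,5,6,7,8,8a-hexahydro-1,2-benzodioxin-7-yl hexadecanoate | CCCCCCCCCCCCCCCC(=O)O[C@H]1CC(C)(C)C2=C[C@H](OCC)OO[C@]2(C)C1 | intermediate
13 | ethyl (2Z)-[(2R,4S)-4-(hexadecanoyloxy)-2-hydroxy-2,6,6-trimethylcyclohexylidene]acetate | CCCCCCCCCCCCCCCC(=O)O[C@H]1CC(C)(C)/C(=C/C(=O)OCC)[C@](C)(O)C1 | intermediate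
14 | (−)-3-O-palmitoylloliolide, (6S,7aR)-4,4,7a-trimethyl-2-oxo-2,4,5,6,7,7a-hexahydro-1-benzofuran-6-yl hexadecanoate | CCCCCCCCCCCCCCCC(=O)O[C@H]1CC(C)(C)C2=CC(=O)O[C@]2(C)C1 | target

Total step count: 8. Longest linear sequence: 8 steps (1 → 14); 8 and 10 enter as purchased reagents.

Steps most likely to fail

Step 7. Singlet oxygen may be diverted into ene hydroperoxidation of the tetrasubstituted ring alkene or dioxetane cleavage of the enol ether, and attack may occur partly on the ester face. The C7a epimer would then appear after step 8 as the epimeric lactone, to be removed by chromatography. The fallback is peroxide-free, takes its face control from a free hydroxyl, sets out from 7 and returns at 14. Suzuki coupling of 7 with 10 under the step 6 conditions should give (1R)-4-[(E)-2-ethoxyethenyl]-3,5,5-trimethylcyclohex-3-en-1-ol F1. Mild hydrolysis (aq. oxalic acid, THF, 0 °C) would give the β,γ-unsaturated hydroxy aldehyde F2, and Pinnick oxidation (NaClO2, NaH2PO4, 2-methyl-2-butene, t-BuOH/H2O) the hydroxy acid F3. Hydroxyl-directed epoxidation (VO(acac)2 cat., t-BuOOH, CH2Cl2) should deliver oxygen syn to the C6 hydroxyl. The carboxyl group then opens the epoxide at C7a with inversion, so that O1 ends trans to the C6 oxygen in the cis-fused dihydroxy lactone F4. Acylation of the secondary hydroxyl with 8 (pyridine, DMAP, CH2Cl2) would give the hydroxy lactone palmitate F5, and dehydration of the tertiary β-hydroxy lactone (SOCl2, pyridine, 0 °C) returns to 14.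

Step 6. Oxidative addition and transmetalation at the hindered tetrasubstituted enol triflate may be slow, leaving protodeboronation of 10 and hydrolysis of the enol ether on work-up as the faster processes. The fallback replaces cross-coupling by carbonyl addition, sets out from 4 and returns at 11. Addition of lithium ethoxyacetylide, LiC≡COEt (ethoxyacetylene, n-BuLi, THF, −78 °C), to ketone 4 should give the ethoxyethynyl carbinol F6 as inconsequential C1 epimers. LiAlH4 (THF, 0 °C) should trans-reduce the alkynyl ether to the (E)-2-ethoxyvinyl carbinol F7. Dehydration of the tertiary allylic alcohol toward its only β-hydrogen (methyl N-(triethylammoniosulfonyl)carbamate, toluene, 50 °C) would give the silyl dienol ether F8. TBAF (THF) then releases the alcohol F1, and acylation with 8 (pyridine, DMAP, CH2Cl2) gives 11.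

Step 8. The peroxy acetal may fragment by other base- or trace-acid-induced pathways before the acetal hydrogen is removed, or lactonisation may stall at hydroxy ester 13. The fallback replaces the redox-neutral cleavage by reduction then oxidation, sets out from 12 and returns at 14. Thiourea (MeOH, 0 °C) should reduce the O–O bond; the resulting ethyl hemiacetal loses ethanol and the (Z)-hydroxy enal closes to the lactol F9. MnO2 (CH2Cl2, rt) would oxidise this allylic lactol to 14.

Further compounds
F1 | step 7 | (1R)-4-[(E)-2-ethoxyethenyl]-3,5,5-trimethylcyclohex-3-en-1-ol | O[C@H]1CC(C)(C)C(/C=C/OCC)=C(C)C1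
F2 | step 7 | 2-[(4R)-4-hydroxy-2,6,6-trimethylcyclohex-1-en-1-yl]acetaldehyde | O[C@H]1CC(C)(C)C(CC=O)=C(C)C1
F3 | step 7 | 2-[(4R)-4-hydroxy-2,6,6-trimethylcyclohex-1-en-1-yl]acetic acid | O[C@H]1CC(C)(C)C(CC(=O)O)=C(C)C1
F4 | step 7 | (3aR,6S,7aR)-3a,6-dihydroxy-4,4,7a-trimethylhexahydro-1-benzofuran-2(3H)-one | O[C@H]1CC(C)(C)[C@]2(O)CC(=O)O[C@]2(C)C1
F5 | step 7 | (3aR,6S,7aR)-3a-hydroxy-4,4,7a-trimethyl-2-oxooctahydro-1-benzofuran-6-yl hexadecanoate | CCCCCCCCCCCCCCCC(=O)O[C@H]1CC(C)(C)[C@]2(O)CC(=O)O[C@]2(C)C1
F6 | step 6 | (4R,6R)-4-[(tert-butyldimethylsilyl)oxy]-1-(ethoxyethynyl)-2,2,6-trimethylcyclohexan-1-ol (C1 epimers) | C[C@@H]1C[C@@H](O[Si](C)(C)C(C)(C)C)CC(C)(C)C1(O)C#COCC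
F7 | step 6 | (4R,6R)-4-[(tert-butyldimethylsilyl)oxy]-1-[(E)-2-ethoxyethenyl]-2,2,6-trimethylcyclohexan-1-ol (C1 epimers) | C[C@@H]1C[C@@H](O[Si](C)(C)C(C)(C)C)CC(C)(C)C1(O)/C=C/OCC
F8 | step 6 | tert-butyl{[(1R)-4-[(E)-2-ethoxyethenyl]-3,5,5-trimethylcyclohex-3-en-1-yl]oxy}dimethylsilane | CC(C)(C)[Si](C)(C)O[C@H]1CC(C)(C)C(/C=C/OCC)=C(C)C1
F9 | step 8 | (6S,7aR)-2-hydroxy-4,4,7a-trimethyl-2,4,5,6,7,7a-hexahydro-1-benzofuran-6-yl hexadecanoate (C2 anomers) | CCCCCCCCCCCCCCCC(=O)O[C@H]1CC(C)(C)C2=CC(O)O[C@]2(C)C1
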